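**Retrosynthetic overview**

- Feature: flavone atoms O1, C2, C3–O, C4=O, C4a, C8a and C8–O (ring C plus the C8 carbon) are the skeleton of kojic acid, and O7, the only free hydroxyl of ring A, can be the oxygen of an ester carbonyl.
- Target 16 comes from its 4'-benzyl ether 15 by hydrogenolysis; 15 is disconnected at C7–C8, a vinylogous Dieckmann closure of ring A from pyranone 13.
- 13 comes from β-keto ester 12 by enol O-methylation; 12 is disconnected at C4a–C5, a Negishi acylation of the C3-zincated pyranone with methoxymalonyl half chloride 9.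
- Pyranone 5 comes from kojic acid by C6 iodination, double O-methylation and Suzuki coupling with boronic acid 4.
- Ring order: ring C is bought as kojic acid, ring B is attached by cross-coupling, ring A is formed last.

Key step: step 9

Remarks on the chemistry: pyranone positions are numbered as in kojic acid (O1, C2 bearing the CH2O group, C3, C4=O, C5–O, C6) up to compound 13, and flavone numbering is used from 14 on. Compounds 8, 9, 12 and 14 each carry one stereocentre that is racemic and is lost later; the target has no stereocentre.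

**Route**

Step 1
Reactants: 1 kojic acid
Product: 2 5-hydroxy-2-(hydroxymethyl)-6-iodo-4H-pyran-4-one
Conditions: NIS (1.0 equiv), DMF, 0 °C to rt
Reagents that add atoms: N-iodosuccinimide, O=C1CCC(=O)N1I
Why: Electrophilic iodination of the C5 enol should occur at C6, its β-carbon and the position at which kojic acid reacts with electrophiles in Mannich, aldol and halogenation reactions.

Step 2
Reactants: 2 5-hydroxy-2-(hydroxymethyl)-6-iodo-4H-pyran-4-one
Product: 3 6-iodo-5-methoxy-2-(methoxymethyl)-4H-pyran-4-one
Conditions: MeI (excess), Ag2O, DMF, rt, dark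
Reagents that add atoms: iodomethane, CI
Why: Purdie methylation etherifies both the acidic enol hydroxyl and the primary alcohol without a free alkoxide, so the C6 iodide, a vinylogous acyl iodide, is not exposed to addition-elimination.

Step 3
Reactants: 3 6-iodo-5-methoxy-2-(methoxymethyl)-4H-pyran-4-one; 4 4-(benzyloxy)phenylboronic acid
Product: 5 6-[4-(benzyloxy)phenyl]-5-methoxy-2-(methoxymethyl)-4H-pyran-4-one
Conditions: Pd(PPh3)4 (5 mol %), K2CO3, 1,4-dioxane/H2O, 80 °C
Reagents that add atoms: none
Why: Suzuki-Miyaura coupling, in which the electron-poor C6–I bond should add readily to zerovalent palladium while the ethers are inert.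

Step 4
Reactants: 5 6-[4-(benzyloxy)phenyl]-5-methoxy-2-(methoxymethyl)-4H-pyran-4-one
Product: 6 6-[4-(benzyloxy)phenyl]-3-iodo-5-methoxy-2-(methoxymethyl)-4H-pyran-4-one
Conditions: I2 (0.6 equiv), (NH4)2Ce(NO3)6 (1.1 equiv), MeCN, 50 °C
Reagents that add atoms: iodine, II
Why: Oxidative electrophilic iodination with iodine and tetravalent cerium, the method used for C3 iodination of flavones, should attack C3, the only free pyranone carbon and the β-carbon of the O1–C2=C3 enol ether, in preference to the benzyloxyphenyl ring, which is deactivated by conjugation with the pyranone carbonyl.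

Step 5
Reactants: 7 dimethyl methoxymalonate
Product: 8 potassium 2-methoxy-3-methoxy-3-oxopropanoate (racemic)
Conditions: KOH (1.0 equiv), MeOH, 0 °C to rt; evaporate
Reagents that add atoms: potassium hydroxide, [K+].[OH-]
Why: Monosaponification of a symmetrical malonate with one equivalent of hydroxide stops at the half-ester salt, because the carboxylate formed deactivates the second ester toward hydrolysis.

Step 6
Reactants: 8 potassium 2-methoxy-3-methoxy-3-oxopropanoate
Product: 9 methyl 3-chloro-2-methoxy-3-oxopropanoate (racemic, used crude)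
Conditions: (COCl)2, cat. DMF, CH2Cl2, 0 °C to rt
Reagents that add atoms: oxalyl chloride, O=C(Cl)C(=O)Cl
Why: Acid chloride formation from a carboxylate salt with oxalyl chloride under Vilsmeier catalysis runs cold and without the free malonic half acid, which avoids decarboxylation.

Step 7
Reactants: 6 6-[4-(benzyloxy)phenyl]-3-iodo-5-methoxy-2-(methoxymethyl)-4H-pyran-4-one; 9 methyl 3-chloro-2-methoxy-3-oxopropanoate
Product: 12 methyl 3-{6-[4-(benzyloxy)phenyl]-5-methoxy-2-(methoxymethyl)-4-oxo-4H-pyran-3-yl}-2-methoxy-3-oxopropanoate (racemic), via pyranonylmagnesium chloride 10 (not isolated), via pyranonylzinc chloride 11 (not isolated)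
Conditions: iPrMgCl·LiCl (1.1 equiv), THF, −40 °C; ZnCl2 (1.2 equiv), −40 to 0 °C; then 9 (1.5 equiv), Pd(PPh3)4 (5 mol %), 0 °C to rt
Reagents that add atoms: none
Why: Iodine-magnesium exchange on the electron-poor alkenyl iodide should outrun proton transfer and carbonyl addition at −40 °C, transmetalation to zinc gives a weakly basic C3 nucleophile that tolerates the acidic hydrogen of 9 and of 12, and Negishi acylation under zerovalent palladium catalysis forms the bond that becomes C4a–C5.

Step 8
Reactants: 12 methyl 3-{6-[4-(benzyloxy)phenyl]-5-methoxy-2-(methoxymethyl)-4-oxo-4H-pyran-3-yl}-2-methoxy-3-oxopropanoate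
Product: 13 methyl (Z)-3-{6-[4-(benzyloxy)phenyl]-5-methoxy-2-(methoxymethyl)-4-oxo-4H-pyran-3-yl}-2,3-dimethoxyacrylate
Conditions: K2CO3, Me2SO4, DMF, rt
Reagents that add atoms: dimethyl sulfate, COS(=O)(=O)OC
Why: Enolate O-alkylation of the β-keto ester with a hard methylating agent in a dissociating solvent should favour oxygen over the hindered, fully substituted α-carbon, and the non-chelated W-shaped potassium enolate should place the new methoxy group trans to the ester, which is the Z isomer.

Step 9
Reactants: 13 methyl (Z)-3-{6-[4-(benzyloxy)phenyl]-5-methoxy-2-(methoxymethyl)-4-oxo-4H-pyran-3-yl}-2,3-dimethoxyacrylate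
Product: 15 2-[4-(benzyloxy)phenyl]-7-hydroxy-3,5,6,8-tetramethoxy-4H-chromen-4-one, via cyclohexadienone 14 (not isolated)
Conditions: LiN(SiMe3)2 (2.5 equiv), THF (0.02 M), −78 °C to rt; aq. HCl work-up
Reagents that add atoms: none
Why: LiN(SiMe3)2 removes a proton from the C8 methylene, the vinylogous α-position of the C4 carbonyl and the only acidic carbon because the C5 carbonyl is locked as its methyl enol ether; the dienolate adds through C8 to the C7 ester carbonyl, methoxide is lost, and dienone 14 is deprotonated at C8 to the 7-phenoxide, which makes the sequence irreversible. The closest known reaction type is the Claisen or Dieckmann acylation of γ-deprotonated 2-alkyl-4-pyranones by esters, as used in polyketide-type aromatisations. Ring A closes in the 6-exo-trig mode by formation of the C7–C8 bond. No stereocentre remains, since the C8 centre of 14 is erased on aromatisation. The step needs the ester cis to the pyranone across C5=C6, which the Z enol ether provides; any E isomer should equilibrate, because the dienolate charge is delocalised through C4a into the acrylate and lowers the C5–C6 rotation barrier, and because released methoxide adds reversibly to the push-pull alkene. O7 emerges as the only free hydroxyl because every other ring A oxygen enters as a methyl ether.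

Step 10
Reactants: 15 2-[4-(benzyloxy)phenyl]-7-hydroxy-3,5,6,8-tetramethoxy-4H-chromen-4-one
Product: 16 7-hydroxy-2-(4-hydroxyphenyl)-3,5,6,8-tetramethoxy-4H-chromen-4-one (target)
Conditions: H2 (1 atm), Pd/C (palladium on carbon, 10 %), EtOAc/MeOH, rt
Reagents that add atoms: none
Why: Hydrogenolysis of the benzyl aryl ether should leave the tetrasubstituted, electron-rich C2=C3 bond of the 3-methoxyflavone and the aryl methyl ethers untouched at 1 atm and room temperature.

**Compound list**

1 | kojic acid, 5-hydroxy-2-(hydroxymethyl)-4H-pyran-4-one | OCc1cc(=O)c(O)co1 | starting material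
2 | 5-hydroxy-2-(hydroxymethyl)-6-iodo-4H-pyran-4-one | OCc1cc(=O)c(O)c(I)o1 | intermediate
3 | 6-iodo-5-methoxy-2-(methoxymethyl)-4H-pyran-4-one | COCc1cc(=O)c(OC)c(I)o1 | intermediate
4 | 4-(benzyloxy)phenylboronic acid | OB(O)c1ccc(OCc2ccccc2)cc1 | starting material
5 | 6-[4-(benzyloxy)phenyl]-5-methoxy-2-(methoxymethyl)-4H-pyran-4-one | COCc1cc(=O)c(OC)c(-c2ccc(OCc3ccccc3)cc2)o1 | intermediate
6 | 6-[4-(benzyloxy)phenyl]-3-iodo-5-methoxy-2-(methoxymethyl)-4H-pyran-4-one | COCc1oc(-c2ccc(OCc3ccccc3)cc2)c(OC)c(=O)c1I | intermediate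
7 | dimethyl methoxymalonate | COC(C(=O)OC)C(=O)OC | starting material
8 | potassium 2-methoxy-3-methoxy-3-oxopropanoate (racemic) | [K+].COC(C([O-])=O)C(=O)OC | intermediate
9 | methyl 3-chloro-2-methoxy-3-oxopropanoate (racemic) | COC(C(Cl)=O)C(=O)OC | intermediate
10 | chloro{6-[4-(benzyloxy)phenyl]-5-methoxy-2-(methoxymethyl)-4-oxo-4H-pyran-3-yl}magnesium | COCc1oc(-c2ccc(OCc3ccccc3)cc2)c(OC)c(=O)c1[Mg]Cl | intermediate
11 | chloro{6-[4-(benzyloxy)phenyl]-5-methoxy-2-(methoxymethyl)-4-oxo-4H-pyran-3-yl}zinc | COCc1oc(-c2ccc(OCc3ccccc3)cc2)c(OC)c(=O)c1[Zn]Cl | intermediate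
12 | methyl 3-{6-[4-(benzyloxy)phenyl]-5-methoxy-2-(methoxymethyl)-4-oxo-4H-pyran-3-yl}-2-methoxy-3-oxopropanoate (racemic) | COCc1oc(-c2ccc(OCc3ccccc3)cc2)c(OC)c(=O)c1C(=O)C(OC)C(=O)OC | intermediate
13 | methyl (Z)-3-{6-[4-(benzyloxy)phenyl]-5-methoxy-2-(methoxymethyl)-4-oxo-4H-pyran-3-yl}-2,3-dimethoxyacrylate | COCc1oc(-c2ccc(OCc3ccccc3)cc2)c(OC)c(=O)c1/C(OC)=C(/OC)C(=O)OC | intermediate
14 | 2-[4-(benzyloxy)phenyl]-3,5,6,8-tetramethoxy-4H-chromene-4,7(8H)-dione (racemic at C8) | COC1C(=O)C(OC)=C(OC)C2=C1OC(-c3ccc(OCc4ccccc4)cc3)=C(OC)C2=O | intermediate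
15 | 2-[4-(benzyloxy)phenyl]-7-hydroxy-3,5,6,8-tetramethoxy-4H-chromen-4-one | COc1c(O)c(OC)c2oc(-c3ccc(OCc4ccccc4)cc3)c(OC)c(=O)c2c1OC | intermediate
16 | 7-hydroxy-2-(4-hydroxyphenyl)-3,5,6,8-tetramethoxy-4H-chromen-4-one | COc1c(O)c(OC)c2oc(-c3ccc(O)cc3)c(OC)c(=O)c2c1OC | target

**Step count**

Total: 10 steps. Longest linear sequence: 8 steps (1, 2, 3, 4, 7, 8, 9, 10 from kojic acid); steps 5 and 6 form the side branch.

**Steps most likely to fail**

Step 9. The ester carbonyl is part of a vinylogous carbonate and may be attacked too slowly, so that the dienolate is lost to intermolecular conjugate addition or the wrong alkene geometry persists. The fallback sets out from 13 and raises the electrophilicity of C7. Selective methyl ester cleavage with Me3SnOH (1,2-dichloroethane, 80 °C) should give (Z)-3-{6-[4-(benzyloxy)phenyl]-5-methoxy-2-(methoxymethyl)-4-oxo-4H-pyran-3-yl}-2,3-dimethoxyacrylic acid F1. Carbonyldiimidazole in THF should convert it into the acyl imidazolide F2. Treatment of F2 with LiN(SiMe3)2 at −78 °C should then close ring A by acylation of the C8 dienolate with loss of imidazole, and the route is rejoined at 15.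

Step 7. The C3 carbanion may be quenched by proton transfer from the methoxymethyl group, may open the pyranone by β-elimination, or may enolise acid chloride 9 to a ketene. The fallback sets out from 6 and avoids any C3 organometallic nucleophile. Hydroxycarbonylation catalysed by Pd(OAc)2 and dppf (CO 1 atm, H2O, Et3N, DMF, 70 °C) should give 6-[4-(benzyloxy)phenyl]-5-methoxy-2-(methoxymethyl)-4-oxo-4H-pyran-3-carboxylic acid F3. Carbonyldiimidazole should give the acyl imidazolide F4. A magnesium-mediated decarboxylative Claisen condensation of F4 with potassium salt 8 (MgCl2, Et3N, MeCN, rt to 50 °C) should deliver the β-keto ester, and the route is rejoined at 12.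

Step 8. Methylation may go to carbon instead of oxygen, or the enol ether may form mainly with the ester trans to the pyranone. The fallback sets out from 12 and replaces enolate alkylation by acetalisation and elimination under thermodynamic control. Trimethyl orthoformate in MeOH with catalytic H2SO4 should give the dimethyl ketal methyl 3-{6-[4-(benzyloxy)phenyl]-5-methoxy-2-(methoxymethyl)-4-oxo-4H-pyran-3-yl}-2,3,3-trimethoxypropanoate F5. Acid-catalysed loss of methanol (cat. TsOH, toluene, reflux) should give the more stable enol ether with the methoxy group trans to the ester, and the route is rejoined at 13.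

**Further compounds**

F1 | step 9 | (Z)-3-{6-[4-(benzyloxy)phenyl]-5-methoxy-2-(methoxymethyl)-4-oxo-4H-pyran-3-yl}-2,3-dimethoxyacrylic acid | COCc1oc(-c2ccc(OCc3ccccc3)cc2)c(OC)c(=O)c1/C(OC)=C(/OC)C(=O)O
F2 | step 9 | (Z)-3-{6-[4-(benzyloxy)phenyl]-5-methoxy-2-(methoxymethyl)-4-oxo-4H-pyran-3-yl}-1-(1H-imidazol-1-yl)-2,3-dimethoxyprop-2-en-1-one | COCc1oc(-c2ccc(OCc3ccccc3)cc2)c(OC)c(=O)c1/C(OC)=C(/OC)C(=O)n4ccnc4
F3 | step 7 | 6-[4-(benzyloxy)phenyl]-5-methoxy-2-(methoxymethyl)-4-oxo-4H-pyran-3-carboxylic acid | COCc1oc(-c2ccc(OCc3ccccc3)cc2)c(OC)c(=O)c1C(=O)O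
F4 | step 7 | 2-[4-(benzyloxy)phenyl]-5-(1H-imidazole-1-carbonyl)-3-methoxy-6-(methoxymethyl)-4H-pyran-4-one | COCc1oc(-c2ccc(OCc3ccccc3)cc2)c(OC)c(=O)c1C(=O)n4ccnc4
F5 | step 8 | methyl 3-{6-[4-(benzyloxy)phenyl]-5-methoxy-2-(methoxymethyl)-4-oxo-4H-pyran-3-yl}-2,3,3-trimethoxypropanoate | COCc1oc(-c2ccc(OCc3ccccc3)cc2)c(OC)c(=O)c1C(OC)(OC)C(OC)C(=O)OC
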